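The target is disconnected at the aryl–C1 bond and then into three aldehydes: the whole chain C1–C8 (C1 benzylic) is butanal (C5–C8) extended head to tail by two acetaldehyde units (C3–C4, then C1–C2), and its syn 1,3-dioxygen pattern at C3 (S) and C5 (R) is the signature of a repeated acetate aldol. One aldolase reaction forms the C4–C5 and C2–C3 bonds, sets both carbinol centres and closes a six-membered oxane lactol (C5–O to C1) that halts chain growth. Its precursors are simply butanal and acetaldehyde. A benzyl-protected guaiacyl Grignard reagent then adds to C1; peracetylation and a single hydrogenolysis remove the C1 oxygen and the benzyl group.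

Key step: step 1

Assumption: a butanal-accepting, acetaldehyde-tolerant DERA variant is taken as available; the anomeric centre of 5 and the C1 carbinol of 9 and 10 are carried as mixtures because both centres are destroyed later.

Step 1
Reactants: 1 butanal; 2 acetaldehyde (two equivalents)
Product: 5 (4R,6R)-6-propyloxane-2,4-diol (anomer mixture), via (3R)-3-hydroxyhexanal 3 (not isolated), via (3R,5R)-3,5-dihydroxyoctanal 4 (not isolated)
Conditions: DERA (engineered, cell-free extract), 1 (1.5 equiv), 2 (2.0 equiv, slow feed), triethanolamine buffer pH 7.2, 25 °C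
Reagents that add atoms: none
Why: The active-site lysine condenses with acetaldehyde to an enamine that adds to the carbonyl of butanal, hydrolysis releases 3, and 3 is taken up as acceptor for a second enamine addition to give 4. The closest known reaction type is the aldolase-catalysed sequential addition of two acetaldehyde donors to an acceptor aldehyde, which delivers 2,4-dideoxyhexose-type lactols. Aldehyde 4 closes the oxane ring by 6-exo-trig hemiacetalisation of the C5 hydroxyl onto the C1 carbonyl; the anomeric centre equilibrates and is lost in step 3. Both carbinol centres are catalyst-controlled: the enzyme presents the enamine to the same carbonyl face in each round, giving R at the carbinol of 3 (C5 of 4) and R again at C3 of 4, that is the syn array which is named 3S,5R in the target once C1 loses its oxygen and the CIP ranking at C3 changes. The step needs cross- over homo-aldol selectivity and a stop after two additions: butanal is not expected to serve as donor in the small donor pocket, a slow acetaldehyde feed against excess butanal disfavours acetaldehyde as first acceptor, and lactol 5 has no free carbonyl to accept a third unit. Each aldol step is reversible and the lactol is the thermodynamic sink, so partial adducts should be drawn forward to 5.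

Step 2
Reactants: 6 4-bromo-2-methoxyphenol
Product: 7 1-(benzyloxy)-4-bromo-2-methoxybenzene
Conditions: BnBr (1.1 equiv), K2CO3 (1.5 equiv), DMF, rt
Reagents that add atoms: benzyl bromide, BrCc1ccccc1
Why: Williamson ether synthesis, in which the phenoxide formed by K2CO3 displaces bromide from benzyl bromide by SN2 while the aryl bromide stays inert.

Step 3
Reactants: 7 1-(benzyloxy)-4-bromo-2-methoxybenzene; 5 (4R,6R)-6-propyloxane-2,4-diol
Product: 9 (3R,5R)-1-[4-(benzyloxy)-3-methoxyphenyl]octane-1,3,5-triol (both C1 epimers), via [4-(benzyloxy)-3-methoxyphenyl]magnesium bromide 8 (not isolated)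
Conditions: 7 (4 equiv), Mg, cat. I2, THF, 40 °C; then 5, THF, 0 °C to rt; aq NH4Cl
Reagents that add atoms: none
Why: Magnesium insertion gives Grignard reagent 8, two equivalents of which deprotonate the hydroxyls of 5, the magnesium lactolate equilibrates with its open-chain aldehyde form (the alkoxide of 4), and a further equivalent undergoes Grignard 1,2-addition at C1; the new C1 carbinol forms without control, which is harmless because step 5 removes it, and C3 and C5 are not touched.

Step 4
Reactants: 9 (3R,5R)-1-[4-(benzyloxy)-3-methoxyphenyl]octane-1,3,5-triol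
Product: 10 (3R,5R)-1-[4-(benzyloxy)-3-methoxyphenyl]octane-1,3,5-triyl triacetate (both C1 epimers)
Conditions: Ac2O (4.5 equiv), pyridine, cat. DMAP, CH2Cl2, 0 °C to rt
Reagents that add atoms: acetic anhydride, CC(=O)OC(C)=O
Why: DMAP-catalysed O-acylation (nucleophilic acyl substitution) should esterify all three secondary alcohols without affecting the benzyl ether or the stereocentres, and it turns the benzylic hydroxyl into a leaving group suited to hydrogenolysis.

Step 5
Reactants: 10 (3R,5R)-1-[4-(benzyloxy)-3-methoxyphenyl]octane-1,3,5-triyl triacetate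
Product: 11 (3S,5R)-1-(4-hydroxy-3-methoxyphenyl)octane-3,5-diyl diacetate
Conditions: H2 (1 atm), 10% Pd/C, EtOAc–AcOH (10:1), rt
Reagents that add atoms: none
Why: Palladium-catalysed hydrogenolysis should cleave both benzylic C–O bonds, the O-benzyl ether (to the phenol) and the electron-rich benzylic C1 acetate (to CH2), while the non-benzylic C3 and C5 acetates are inert, so the 3S,5R configuration is kept.

Compound list
1 | butanal | CCCC=O | starting material
2 | acetaldehyde | CC=O | starting material
3 | (3R)-3-hydroxyhexanal (formed in the flask, not isolated) | CCC[C@@H](O)CC=O | intermediate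
4 | (3R,5R)-3,5-dihydroxyoctanal (formed in the flask, not isolated) | CCC[C@@H](O)C[C@@H](O)CC=O | intermediate
5 | (4R,6R)-6-propyloxane-2,4-diol (anomer mixture) | CCC[C@@H]1C[C@@H](O)CC(O)O1 | intermediate
6 | 4-bromo-2-methoxyphenol | COc1cc(Br)ccc1O | starting material
7 | 1-(benzyloxy)-4-bromo-2-methoxybenzene | COc1cc(Br)ccc1OCc1ccccc1 | intermediate
8 | [4-(benzyloxy)-3-methoxyphenyl]magnesium bromide (formed in the flask, not isolated) | COc1cc([Mg]Br)ccc1OCc1ccccc1 | intermediate
9 | (3R,5R)-1-[4-(benzyloxy)-3-methoxyphenyl]octane-1,3,5-triol (both C1 epimers) | CCC[C@@H](O)C[C@@H](O)CC(O)c1ccc(OCc2ccccc2)c(OC)c1 | intermediate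
10 | (3R,5R)-1-[4-(benzyloxy)-3-methoxyphenyl]octane-1,3,5-triyl triacetate (both C1 epimers) | CCC[C@@H](OC(C)=O)C[C@@H](OC(C)=O)CC(OC(C)=O)c1ccc(OCc2ccccc2)c(OC)c1 | intermediate
11 | (3S,5R)-1-(4-hydroxy-3-methoxyphenyl)octane-3,5-diyl diacetate | CCC[C@H](C[C@H](CCc1ccc(O)c(OC)c1)OC(C)=O)OC(C)=O | target

Total step count: 5
Longest linear sequence: 4 steps (1, 3, 4, 5 or 2, 3, 4, 5)

Steps most likely to fail

Step 1. Butanal may be turned over too slowly as acceptor, so that acetaldehyde self-addition (homo- instead of cross-aldol) and acetaldehyde-induced enzyme deactivation take over and little cross-product accumulates. The fallback replaces the enzyme by catalyst- and substrate-controlled chemistry. Setting out from butanal 1, a Ti(OiPr)4/BINOL-catalysed vinylogous Mukaiyama aldol addition of 1-methoxy-1,3-bis(trimethylsilyloxy)buta-1,3-diene (BINOL enantiomer chosen for the 5R carbinol, acidic desilylation on work-up) should give methyl (5R)-5-hydroxy-3-oxooctanoate F1. Narasaka–Prasad reduction (Et2BOMe, NaBH4, THF–MeOH, −78 °C) should then give the syn diol methyl (3R,5R)-3,5-dihydroxyoctanoate F2 by hydride delivery to the boron chelate. Acid-catalysed lactonisation (cat. TsOH, toluene) should give (4R,6R)-4-hydroxy-6-propyloxan-2-one F3, and DIBAL-H (CH2Cl2, −78 °C) should reduce F3 to lactol 5, where the route resumes.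

Step 3. The magnesium lactolate may open sluggishly or aggregate, and the liberated β-alkoxy aldehyde may be enolised by the basic reagent (retro-aldol or elimination) before it is arylated, which would erode conversion and put C3 at risk. The fallback forms the C1–aryl bond by acyl substitution on a protected lactone instead of addition to a free lactol. Setting out from lactol 5, oxidation with Br2/BaCO3 in water should give the lactone (4R,6R)-4-hydroxy-6-propyloxan-2-one F3, the relay compound of the first fallback. Silylation (TBSCl, imidazole, DMF) should give (4R,6R)-4-[(tert-butyldimethylsilyl)oxy]-6-propyloxan-2-one F4. Bromine–lithium exchange on 7 (n-BuLi, THF, −78 °C) should give [4-(benzyloxy)-3-methoxyphenyl]lithium F5, one equivalent of which should add once to the lactone carbonyl of F4 at −78 °C to give (3R,5R)-1-[4-(benzyloxy)-3-methoxyphenyl]-3-[(tert-butyldimethylsilyl)oxy]-5-hydroxyoctan-1-one F6. NaBH4 in MeOH should reduce the ketone to (3R,5R)-1-[4-(benzyloxy)-3-methoxyphenyl]-3-[(tert-butyldimethylsilyl)oxy]octane-1,5-diol F7 (both C1 epimers), and TBAF in THF should release triol 9, where the route resumes.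

Step 5. Cleavage of the benzylic C–O bond may lag behind O-debenzylation or stop through catalyst deactivation, so that the C1 acetate survives in the debenzylated product. The fallback removes the C1 oxygen heterolytically before the hydrogenation. Setting out from triacetate 10, ionic hydrogenation (Et3SiH, TFA, CH2Cl2, 0 °C) should ionise the p-alkoxybenzylic acetate and transfer hydride to the cation to give (3S,5R)-1-[4-(benzyloxy)-3-methoxyphenyl]octane-3,5-diyl diacetate F8. A plain O-debenzylation (H2, Pd/C, EtOAc, rt) should then give 11; any styrene formed by proton loss from the cation would be saturated in the same hydrogenation.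

Further compounds
F1 | step 1 | methyl (5R)-5-hydroxy-3-oxooctanoate | CCC[C@@H](O)CC(=O)CC(=O)OC
F2 | step 1 | methyl (3R,5R)-3,5-dihydroxyoctanoate | CCC[C@@H](O)C[C@@H](O)CC(=O)OC
F3 | step 1 | (4R,6R)-4-hydroxy-6-propyloxan-2-one | CCC[C@@H]1C[C@@H](O)CC(=O)O1
F4 | step 3 | (4R,6R)-4-[(tert-butyldimethylsilyl)oxy]-6-propyloxan-2-one | CCC[C@@H]1C[C@@H](O[Si](C)(C)C(C)(C)C)CC(=O)O1
F5 | step 3 | [4-(benzyloxy)-3-methoxyphenyl]lithium | [Li]c1ccc(OCc2ccccc2)c(OC)c1
F6 | step 3 | (3R,5R)-1-[4-(benzyloxy)-3-methoxyphenyl]-3-[(tert-butyldimethylsilyl)oxy]-5-hydroxyoctan-1-one | CCC[C@@H](O)C[C@@H](O[Si](C)(C)C(C)(C)C)CC(=O)c1ccc(OCc2ccccc2)c(OC)c1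
F7 | step 3 | (3R,5R)-1-[4-(benzyloxy)-3-methoxyphenyl]-3-[(tert-butyldimethylsilyl)oxy]octane-1,5-diol (both C1 epimers) | CCC[C@@H](O)C[C@@H](O[Si](C)(C)C(C)(C)C)CC(O)c1ccc(OCc2ccccc2)c(OC)c1
F8 | step 5 | (3S,5R)-1-[4-(benzyloxy)-3-methoxyphenyl]octane-3,5-diyl diacetate | CCC[C@@H](OC(C)=O)C[C@@H](OC(C)=O)CCc1ccc(OCc2ccccc2)c(OC)c1
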